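## The problem

Target 20 is two hexasubstituted phloroglucinol rings joined through one methylene carbon. Ring A (C1 to C6) carries butyryl at C1, hydroxyl at C2, C4 and C6, methyl at C3 and the bridge at C5. Ring B (C1' to C6') carries the bridge at C1', hydroxyl at C2' and C6', methyl at C3', methoxy at C4' and butyryl at C5'. There is no stereocentre, so every difficulty is one of position: on each ring three oxygens must be told apart and the two remaining ring carbons must receive different groups. The methylene bridge between two electron-rich rings is the fragile element, because strong Lewis or protic acids cause ipso-protonation and retro-Friedel–Crafts cleavage; acylation of a bridged intermediate under Friedel–Crafts conditions is therefore excluded. The free polyphenol is air-sensitive, so the oxygens should stay protected until the last step and be released without acid. The ring B ketone is enolisable and electrophilic and must be kept away from, or masked against, organolithium reagents. The feature that opens the key step is that C1 (butyryl) and C2 (the hydroxyl carbon between C1 and the methyl carbon C3) are neighbours: an aryne across C1 and C2, flanked by the C6 oxygen and the C3 methyl, can take up the oxygen and the acyl carbon of butyric acid in one operation. This also makes the ring A acyl group the last carbon fragment to enter, from a simple carboxylic acid.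

## Retrosynthesis

**20 to 19.** The four O-benzyl bonds are cut. Benzyl is chosen over methyl or acetal protection because hydrogenolysis is neutral, leaves the ring B methyl ether alone and does not endanger the bridge. The forward reaction must spare two aryl ketones, which chelated, electron-rich acylphloroglucinols normally allow.

**19 to 16 and 17.** The C1 to carbonyl bond and the C2 to oxygen bond of ring A are cut together, leading to silyl triflate 16 (through aryne 18) and butyric acid 17. The neighbouring cuts are worse: Friedel–Crafts or Fries acylation of a bridged diarylmethane needs the acids that scramble the bridge, and lithiation followed by acylation collides with the ring B ketone. The aryne is placed across C1 and C2, not C1 and C6, because the C2 oxygen is the one that the ring A synthesis leaves free without extra steps. The forward reaction needs carboxylate addition at C2, not C1, and acyl transfer faster than protonation of the aryl anion.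

**16 to 15 to 13.** The O-triflyl bond and then the C1 to silicon bond are cut. The silyl group comes from a retro-Brook shift in the ortho-bromophenol 13, run through its bis-silyl derivative 14. Silicon is introduced after the two rings are joined, because an aryl silane on this electron-rich ring would invite ipso-substitution or protodesilylation in the acid-mediated union. The price is that the ring B ketone is present and has to be masked in the flask as its silyl enol ether.

**13 to 12 and 7.** The C5 to methylene bond is cut. The only unsubstituted carbon of bromophenol 12, para to the free hydroxyl and between two benzyloxy groups, is the nucleophile; benzylic alcohol 7 supplies a cation stabilised by three alkoxy groups. Cutting on the ring B side instead would make the acyl-deactivated ring the nucleophile. A cross-coupling would need an additional halogen and a metal on hindered positions. Since each partner has a single reactive site, reversible ionisation of the bridge can only return 13.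

**12 to 10 to 9 to 8.** Ring A is traced to 2,4,6-trihydroxybenzaldehyde 8. Its carbonyl group holds one ortho hydroxyl in a hydrogen bond, so dibenzylation gives 9. The same chelated hydroxyl directs bromination to its ortho carbon, giving 10. The aldehyde is then reduced to the C3 methyl group through carbonate 11, giving 12. This fixes which oxygen stays free and where bromine sits without relying on selectivity in a symmetrical methylphloroglucinol.

**7 to 6 to 5 to 4 to 3 to 1 and 2.** Ring B comes from 2,4,6-trihydroxytoluene 1 and butyryl chloride 2 by Friedel–Crafts acylation to 3, at a stage where no bridge exists. The ketone then orders the oxygens: the two less hindered hydroxyls are benzylated (4), and the one between methyl and carbonyl is methylated last (5). Formylation of the one remaining ring carbon (6) and aldehyde reduction give 7.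

## Roads not taken

**Alternative 1:** Ring B would be built last by a Danheiser benzannulation. The cut goes through C2' to C3', C4' to C5' and C1' to C2', back to the 4-(arylmethyl)-3-silyloxycyclobutenone A2 and 1-methoxypropyne A3. On heating, A2 opens to a vinylketene, adds A3 by [2+2], and four-electron opening followed by six-electron closure gives phenol A1. Its merit is that the methoxy, methyl and hydroxyl positions of ring B follow from the construction, which is more secure than the chelation-controlled alkylation order the chosen plan uses in steps 2 and 3. Its weak point is that A1 still lacks the ring B butyryl group, and putting it on a bridged bis-arene means a Friedel–Crafts or Fries acylation, the acid treatment that the bridge does not tolerate. A2 is also a multistep, sensitive compound, and A1 needs further protecting-group changes. The chosen plan sets against the better regiochemical certainty of this road its short ring B sequence from cheap phenols and an acid-free late acylation.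

**Alternative 2:** Ring A would be made by a [3+3] cyclocondensation. The cut goes through C4 to C5 and C1 to C2. Methylmalonyl dichloride A5 would acylate the 1-methoxy-1,3-bis(trimethylsilyloxy)diene A6, which carries the ring B arylmethyl group, first at its terminal and then at its central carbon, giving the methyl ester A4. Ring A would arise with all three hydroxyls free and with no question of which oxygen to leave unprotected; in this respect it is better than the chosen plan. Its weak points are three. A4 carries a methyl ester where the butyryl group belongs, and turning that ester into a propyl ketone next to three acidic phenols and a second ketone would take several protection and organometallic steps. Preparing A6 requires enol silylation in the presence of the enolisable ring B ketone. Malonyl chlorides with such dienes tend to close through oxygen to pyranones. The chosen plan installs the correct acyl group directly.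

**Alternative 3:** Ring A would be folded biomimetically. The cut is the C1 to C6 bond: under a magnesium alkoxide the C6 methylene of triketo ester A8 would attack the ester carbonyl and aromatise to A7, which is the target with ring B as its dibenzyl ether. This has the best endgame of all four plans: the butyryl group is in place, only two benzyl groups remain, and one hydrogenolysis finishes the synthesis. Its weak point is A8 itself, a 2,4-disubstituted 3,5,7-trioxo ester that must be assembled by polyanion chemistry next to the ring B ketone. A8 can also cyclise three ways: the desired Claisen closure, an aldol closure from C2 onto C7, and lactonisation to a pyranone. If A8 were available and folded cleanly, this road would be shorter. The chosen plan sets against it that every intermediate is a stable, fully aromatic compound and every bond formation has a close precedent.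

Key step: step 12

Remark on the chemistry: the target is achiral, so no step has to control configuration; 2,4,6-trihydroxybenzaldehyde is taken as the commercial source of ring A because its carbonyl group fixes the order of O-benzylation and bromination before it becomes the ring A methyl group.

## Route

Step 1
Reactants: 1 2,4,6-trihydroxytoluene; 2 butyryl chloride
Product: 3 1-(2,4,6-trihydroxy-3-methylphenyl)butan-1-one
Conditions: AlCl3 (3 equiv), PhNO2/CH2Cl2, 0 °C to 40 °C; aq. HCl
Reagents that add atoms: none
Why: Friedel–Crafts C-acylation of a phloroglucinol; the two free ring carbons of 1 are equivalent, so a single ketone should form, and the acyl group deactivates the ring against a second acylation.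

Step 2
Reactants: 3 1-(2,4,6-trihydroxy-3-methylphenyl)butan-1-one
Product: 4 1-[4,6-bis(benzyloxy)-2-hydroxy-3-methylphenyl]butan-1-one
Conditions: BnBr (2.1 equiv), K2CO3, acetone, reflux
Reagents that add atoms: benzyl bromide, BrCc1ccccc1
Why: Williamson etherification under chelation control: the hydroxyl para to the ketone reacts first, then the ortho hydroxyl flanked by hydrogen, while the ortho hydroxyl wedged between methyl and carbonyl, held in the stronger, buttressed hydrogen bond, should remain free.

Step 3
Reactants: 4 1-[4,6-bis(benzyloxy)-2-hydroxy-3-methylphenyl]butan-1-one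
Product: 5 1-[4,6-bis(benzyloxy)-2-methoxy-3-methylphenyl]butan-1-one
Conditions: MeI, Cs2CO3, DMF, 40 °C
Reagents that add atoms: iodomethane, CI
Why: O-methylation of the last, chelated phenol as its caesium phenoxide in a dipolar solvent; the carbonate base is too weak to methylate the ketone alpha carbon.

Step 4
Reactants: 5 1-[4,6-bis(benzyloxy)-2-methoxy-3-methylphenyl]butan-1-one
Product: 6 2,6-bis(benzyloxy)-3-butanoyl-4-methoxy-5-methylbenzaldehyde
Conditions: POCl3, DMF, 0 °C to 50 °C; aq. NaOAc
Reagents that add atoms: N,N-dimethylformamide, CN(C)C=O; water, O
Why: Vilsmeier–Haack formylation at the only unsubstituted ring carbon, which has two ortho benzyloxy groups and a para methoxy group; the ketone, twisted out of conjugation by its two ortho substituents, deactivates little and enolises slowly.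

Step 5
Reactants: 6 2,6-bis(benzyloxy)-3-butanoyl-4-methoxy-5-methylbenzaldehyde
Product: 7 1-[4,6-bis(benzyloxy)-5-(hydroxymethyl)-2-methoxy-3-methylphenyl]butan-1-one
Conditions: NaBH4 (0.5 equiv), THF/MeOH, −10 °C
Reagents that add atoms: none
Why: Chemoselective borohydride reduction of the aldehyde in the presence of a di-ortho-substituted aryl alkyl ketone, which is much slower to accept hydride.

Step 6
Reactants: 8 2,4,6-trihydroxybenzaldehyde
Product: 9 2,4-bis(benzyloxy)-6-hydroxybenzaldehyde
Conditions: BnBr (2.05 equiv), K2CO3, DMF, rt
Reagents that add atoms: benzyl bromide, BrCc1ccccc1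
Why: Williamson etherification; the para hydroxyl and one ortho hydroxyl are alkylated, and the remaining ortho hydroxyl is protected by its hydrogen bond to the aldehyde.

Step 7
Reactants: 9 2,4-bis(benzyloxy)-6-hydroxybenzaldehyde
Product: 10 4,6-bis(benzyloxy)-3-bromo-2-hydroxybenzaldehyde
Conditions: NBS (1.0 equiv), CH2Cl2, −10 °C to 0 °C
Reagents that add atoms: N-bromosuccinimide, O=C1CCC(=O)N1Br
Why: Electrophilic aromatic bromination; in chelated ortho-hydroxyaryl carbonyl compounds halogen enters ortho to the hydrogen-bonded hydroxyl, and the competing carbon lies between two benzyloxy groups and is more hindered.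

Step 8
Reactants: 10 4,6-bis(benzyloxy)-3-bromo-2-hydroxybenzaldehyde
Product: 12 3,5-bis(benzyloxy)-2-bromo-6-methylphenol, via aryl ethyl carbonate 11 (not isolated)
Conditions: ClCO2Et, Et3N, THF, 0 °C; then NaBH4, H2O, 0 °C to rt
Reagents that add atoms: none
Why: Reductive deoxygenation of an ortho-hydroxybenzaldehyde: hydride reduces the aldehyde, the carbonate shifts to the benzylic oxygen and is expelled to give an ortho-quinone methide, which takes a second hydride at carbon; the aryl bromide and benzyl ethers, which hydrogenation would not spare, are untouched.

Step 9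
Reactants: 12 3,5-bis(benzyloxy)-2-bromo-6-methylphenol; 7 1-[4,6-bis(benzyloxy)-5-(hydroxymethyl)-2-methoxy-3-methylphenyl]butan-1-one
Product: 13 1-[4,6-bis(benzyloxy)-5-{[2,6-bis(benzyloxy)-3-bromo-4-hydroxy-5-methylphenyl]methyl}-2-methoxy-3-methylphenyl]butan-1-one
Conditions: BF3·OEt2 (0.3 equiv), CH2Cl2, −40 °C to 0 °C
Reagents that add atoms: none
Why: Friedel–Crafts benzylation: the Lewis acid ionises 7 to a cation stabilised by two ortho and one para alkoxy groups, and the only unsubstituted carbon of 12, para to its hydroxyl, captures it; this is the reaction type used to join benzyl-protected phloroglucinol rings at low temperature, and because each partner has one reactive site any reversal can only regenerate 13.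

Step 10
Reactants: 13 1-[4,6-bis(benzyloxy)-5-{[2,6-bis(benzyloxy)-3-bromo-4-hydroxy-5-methylphenyl]methyl}-2-methoxy-3-methylphenyl]butan-1-one
Product: 15 1-[4,6-bis(benzyloxy)-5-{[2,6-bis(benzyloxy)-4-hydroxy-3-methyl-5-(trimethylsilyl)phenyl]methyl}-2-methoxy-3-methylphenyl]butan-1-one, via bis-silyl ether 14 (not isolated)
Conditions: TMSOTf (2.5 equiv), Et3N, CH2Cl2, 0 °C; hexane, filtration; n-BuLi (1.1 equiv), THF, −78 °C; aq. NH4Cl; K2CO3, MeOH/H2O, 0 °C
Reagents that add atoms: trimethylsilyl trifluoromethanesulfonate, C[Si](C)(C)OS(=O)(=O)C(F)(F)F
Why: Silylation converts the phenol into its trimethylsilyl ether and the ring B ketone into a silyl enol ether that is inert to butyllithium at −78 °C; bromine–lithium exchange at C1 is followed by the retro-Brook 1,3 O-to-C silyl shift, the standard entry to ortho-silyl phenols, and the mild basic work-up returns the ketone.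

Step 11
Reactants: 15 1-[4,6-bis(benzyloxy)-5-{[2,6-bis(benzyloxy)-4-hydroxy-3-methyl-5-(trimethylsilyl)phenyl]methyl}-2-methoxy-3-methylphenyl]butan-1-one
Product: 16 3,5-bis(benzyloxy)-4-{[2,6-bis(benzyloxy)-3-butanoyl-4-methoxy-5-methylphenyl]methyl}-2-methyl-6-(trimethylsilyl)phenyl trifluoromethanesulfonate
Conditions: Tf2O, pyridine, CH2Cl2, −20 °C to 0 °C
Reagents that add atoms: trifluoromethanesulfonic anhydride, O=S(=O)(OS(=O)(=O)C(F)(F)F)C(F)(F)F
Why: O-sulfonylation of the hindered ortho-silyl phenol, the usual last step in making aryne precursors; at low temperature with pyridine the hindered ketone should not be converted into an enol triflate.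

Step 12
Reactants: 16 3,5-bis(benzyloxy)-4-{[2,6-bis(benzyloxy)-3-butanoyl-4-methoxy-5-methylphenyl]methyl}-2-methyl-6-(trimethylsilyl)phenyl trifluoromethanesulfonate; 17 butyric acid
Product: 19 1-[4,6-bis(benzyloxy)-5-{[2,6-bis(benzyloxy)-3-butanoyl-4-hydroxy-5-methylphenyl]methyl}-2-methoxy-3-methylphenyl]butan-1-one, via ring A aryne 18 (not isolated)
Conditions: 17 (3 equiv), CsF (6 equiv), THF, 125 °C, sealed tube
Reagents that add atoms: none
Why: Fluoride attacks silicon of 16 and triflate leaves from the neighbouring carbon, giving aryne 18 with the triple bond between C1 and C2. Caesium butanoate adds through oxygen at C2, the aryne carbon remote from the C6 benzyloxy group, which places the aryl anion at C1 where the adjacent C–O bond stabilises it inductively. The anion then attacks the ester carbonyl through a four-membered transition state that collapses by O-to-C acyl shift to the C1 ketone and the C2 phenoxide, and work-up should give 19. The closest known reaction type is the insertion of arynes from ortho-silylaryl triflates into the carbon to oxygen bond of carboxylic acids to give ortho-hydroxyaryl ketones. No ring is retained and no stereocentre is formed. The step needs site selectivity in the first addition, which the aryne distortion caused by the C6 benzyloxy group should secure against the weak steric counter-effect of the C3 methyl group, and it needs acyl transfer to outrun protonation of the aryl anion, which the high temperature and the proximity of the ester favour. No Lewis or protic acid is present, so the methylene bridge is not at risk, and the twisted, hindered ring B ketone is a poor partner for the aryne.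

Step 13
Reactants: 19 1-[4,6-bis(benzyloxy)-5-{[2,6-bis(benzyloxy)-3-butanoyl-4-hydroxy-5-methylphenyl]methyl}-2-methoxy-3-methylphenyl]butan-1-one
Product: 20 1-{3-[(3-butanoyl-2,6-dihydroxy-4-methoxy-5-methylphenyl)methyl]-2,4,6-trihydroxy-5-methylphenyl}butan-1-one
Conditions: H2 (1 atm), Pd/C, EtOAc/MeOH, rt
Reagents that add atoms: none
Why: Hydrogenolysis of four benzyl aryl ethers under neutral conditions; chelated acylphloroglucinol ketones resist reduction under these conditions and the diarylmethane carbon to carbon bonds are not cleaved.

## Compound list

1 | 2,4,6-trihydroxytoluene | Cc1c(O)cc(O)cc1O | starting material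
2 | butyryl chloride | CCCC(=O)Cl | starting material
3 | 1-(2,4,6-trihydroxy-3-methylphenyl)butan-1-one | CCCC(=O)c1c(O)cc(O)c(C)c1O | intermediate
4 | 1-[4,6-bis(benzyloxy)-2-hydroxy-3-methylphenyl]butan-1-one | CCCC(=O)c1c(OCc2ccccc2)cc(OCc2ccccc2)c(C)c1O | intermediate
5 | 1-[4,6-bis(benzyloxy)-2-methoxy-3-methylphenyl]butan-1-one | CCCC(=O)c1c(OCc2ccccc2)cc(OCc2ccccc2)c(C)c1OC | intermediate
6 | 2,6-bis(benzyloxy)-3-butanoyl-4-methoxy-5-methylbenzaldehyde | CCCC(=O)c1c(OCc2ccccc2)c(C=O)c(OCc2ccccc2)c(C)c1OC | intermediate
7 | 1-[4,6-bis(benzyloxy)-5-(hydroxymethyl)-2-methoxy-3-methylphenyl]butan-1-one | CCCC(=O)c1c(OCc2ccccc2)c(CO)c(OCc2ccccc2)c(C)c1OC | intermediate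
8 | 2,4,6-trihydroxybenzaldehyde | O=Cc1c(O)cc(O)cc1O | starting material
9 | 2,4-bis(benzyloxy)-6-hydroxybenzaldehyde | O=Cc1c(O)cc(OCc2ccccc2)cc1OCc1ccccc1 | intermediate
10 | 4,6-bis(benzyloxy)-3-bromo-2-hydroxybenzaldehyde | O=Cc1c(O)c(Br)c(OCc2ccccc2)cc1OCc1ccccc1 | intermediate
11 | 3,5-bis(benzyloxy)-2-bromo-6-formylphenyl ethyl carbonate (not isolated) | CCOC(=O)Oc1c(Br)c(OCc2ccccc2)cc(OCc2ccccc2)c1C=O | intermediate
12 | 3,5-bis(benzyloxy)-2-bromo-6-methylphenol | Cc1c(O)c(Br)c(OCc2ccccc2)cc1OCc1ccccc1 | intermediate
13 | 1-[4,6-bis(benzyloxy)-5-{[2,6-bis(benzyloxy)-3-bromo-4-hydroxy-5-methylphenyl]methyl}-2-methoxy-3-methylphenyl]butan-1-one | CCCC(=O)c1c(OC)c(C)c(OCc2ccccc2)c(Cc2c(OCc3ccccc3)c(C)c(O)c(Br)c2OCc2ccccc2)c1OCc1ccccc1 | intermediate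
14 | bis-silyl derivative of 13: aryl trimethylsilyl ether on ring A and (Z)-trimethylsilyl enol ether of the ring B ketone (not isolated; enol ether geometry of no consequence) | CC/C=C(\O[Si](C)(C)C)c1c(OC)c(C)c(OCc2ccccc2)c(Cc2c(OCc3ccccc3)c(C)c(O[Si](C)(C)C)c(Br)c2OCc2ccccc2)c1OCc1ccccc1 | intermediate
15 | 1-[4,6-bis(benzyloxy)-5-{[2,6-bis(benzyloxy)-4-hydroxy-3-methyl-5-(trimethylsilyl)phenyl]methyl}-2-methoxy-3-methylphenyl]butan-1-one | CCCC(=O)c1c(OC)c(C)c(OCc2ccccc2)c(Cc2c(OCc3ccccc3)c(C)c(O)c([Si](C)(C)C)c2OCc2ccccc2)c1OCc1ccccc1 | intermediate
16 | 3,5-bis(benzyloxy)-4-{[2,6-bis(benzyloxy)-3-butanoyl-4-methoxy-5-methylphenyl]methyl}-2-methyl-6-(trimethylsilyl)phenyl trifluoromethanesulfonate | CCCC(=O)c1c(OC)c(C)c(OCc2ccccc2)c(Cc2c(OCc3ccccc3)c(C)c(OS(=O)(=O)C(F)(F)F)c([Si](C)(C)C)c2OCc2ccccc2)c1OCc1ccccc1 | intermediate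
17 | butyric acid | CCCC(=O)O | starting material
18 | ring A aryne: 16 without the silyl and triflate groups, triple bond between C1 and C2 of ring A (not isolated) | CCCC(=O)c1c(OC)c(C)c(OCc2ccccc2)c(CC2=C(OCc3ccccc3)C#CC(C)=C2OCc2ccccc2)c1OCc1ccccc1 | intermediate
19 | 1-[4,6-bis(benzyloxy)-5-{[2,6-bis(benzyloxy)-3-butanoyl-4-hydroxy-5-methylphenyl]methyl}-2-methoxy-3-methylphenyl]butan-1-one | CCCC(=O)c1c(O)c(C)c(OCc2ccccc2)c(Cc2c(OCc3ccccc3)c(C)c(OC)c(C(=O)CCC)c2OCc2ccccc2)c1OCc1ccccc1 | intermediate
20 | 1-{3-[(3-butanoyl-2,6-dihydroxy-4-methoxy-5-methylphenyl)methyl]-2,4,6-trihydroxy-5-methylphenyl}butan-1-one | CCCC(=O)c1c(O)c(C)c(O)c(Cc2c(O)c(C)c(OC)c(C(=O)CCC)c2O)c1O | target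

## Step count and risks

Total: 13 steps. Longest linear sequence: 10 steps (steps 1 to 5 and 9 to 13); the ring A branch (steps 6 to 8) joins at step 9.

**Step 12 (key step).** The most likely failure is protonation of the C1 aryl anion by butyric acid or bifluoride before the acyl group has shifted, which would leave simple O-arylation. Addition of butanoate at C1 instead of C2, if the C3 methyl group hinders more than the C6 benzyloxy group directs, and fluoride-induced enolisation of the ring B ketone with capture of the aryne are further risks. The fallback gives up the aryne for this bond set and uses chemistry already in the route. Ketone 4 is ring A of 19 with the butyryl group and the free hydroxyl already in place, and its only unsubstituted carbon is the future bridge carbon. Benzylation of 4 with 7 under the conditions of step 9 would give 19 directly. This fallback sets out from 4 and 7 and returns at 19; no compound outside the route is needed (F0). It loses the late, acid-free entry of the acyl group and uses a slower, acyl-deactivated nucleophile.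

**Step 10.** The aryllithium may be quenched by proton transfer, or butyllithium may attack the carbonyl if enol silylation of the hindered ketone is incomplete; the C-silyl group may also be lost if the work-up turns acidic. The fallback masks the ketone by a redox detour. From 13, LiAlH4 in THF at 0 °C gives the racemic carbinol F1. Hexamethyldisilazane gives the bis(trimethylsilyl) ether F2, used directly. n-BuLi at −78 °C and work-up with K2CO3 in methanol give the ortho-silyl phenol carbinol F3. N-phenylbis(trifluoromethanesulfonimide) with Cs2CO3 triflates only the phenol, giving the silyl triflate carbinol F4. Dess–Martin oxidation then returns to the route at 16.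

**Step 9.** The cation from 7 may be formed without being captured at the hindered carbon of 12, leading to O-benzylation or ether formation, and the Lewis acid may cleave or transfer benzyl groups. The fallback replaces the cationic union by a Negishi coupling. From 12, N-iodosuccinimide iodinates the only free carbon, giving 3,5-bis(benzyloxy)-2-bromo-4-iodo-6-methylphenol F5, which is capped in the flask with hexamethyldisilazane as its trimethylsilyl ether F6. From 7, SOCl2 and pyridine give the benzylic chloride F7, and zinc dust with LiCl gives the ketone-tolerant benzylic zinc chloride F8. Coupling of F6 with F8 (Pd(OAc)2, SPhos, THF) should occur at the carbon to iodine bond ahead of the carbon to bromine bond, and aqueous work-up frees the phenol and returns to the route at 13.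

**Step 4.** The chloroiminium reagent may attack the enol of the ketone instead of the hindered ring carbon, or conversion may stall. The fallback introduces the carbon by cross-coupling. From 5, N-bromosuccinimide in acetonitrile brominates the only free ring carbon, giving 1-[4,6-bis(benzyloxy)-5-bromo-2-methoxy-3-methylphenyl]butan-1-one F9. Migita–Stille coupling with (tributylstannyl)methanol and Pd(PPh3)4 in dioxane then gives the benzylic alcohol and returns to the route at 7, bypassing 6.

**Step 2.** Benzylation may take the wrong ortho hydroxyl or occur on carbon, which would misplace the ring B methoxy group. The fallback fixes the pattern through the ring A intermediate. From 12, methylation with MeI and K2CO3 gives 1,5-bis(benzyloxy)-2-bromo-3-methoxy-4-methylbenzene F10, whose bromine sits between the methoxy and a benzyloxy group. Bromine–lithium exchange with n-BuLi at −78 °C and acylation with N-methoxy-N-methylbutanamide return to the route at 5, replacing steps 1 to 3.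

## Further compounds

F0 | step 12 | none | none
F1 | step 10 | racemic 1-[4,6-bis(benzyloxy)-5-{[2,6-bis(benzyloxy)-3-bromo-4-hydroxy-5-methylphenyl]methyl}-2-methoxy-3-methylphenyl]butan-1-ol | CCCC(O)c1c(OC)c(C)c(OCc2ccccc2)c(Cc2c(OCc3ccccc3)c(C)c(O)c(Br)c2OCc2ccccc2)c1OCc1ccccc1
F2 | step 10 | bis(trimethylsilyl) ether of F1 (racemic, not isolated) | CCCC(O[Si](C)(C)C)c1c(OC)c(C)c(OCc2ccccc2)c(Cc2c(OCc3ccccc3)c(C)c(O[Si](C)(C)C)c(Br)c2OCc2ccccc2)c1OCc1ccccc1
F3 | step 10 | racemic 1-[4,6-bis(benzyloxy)-5-{[2,6-bis(benzyloxy)-4-hydroxy-3-methyl-5-(trimethylsilyl)phenyl]methyl}-2-methoxy-3-methylphenyl]butan-1-ol | CCCC(O)c1c(OC)c(C)c(OCc2ccccc2)c(Cc2c(OCc3ccccc3)c(C)c(O)c([Si](C)(C)C)c2OCc2ccccc2)c1OCc1ccccc1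
F4 | step 10 | racemic 3,5-bis(benzyloxy)-4-{[2,6-bis(benzyloxy)-3-(1-hydroxybutyl)-4-methoxy-5-methylphenyl]methyl}-2-methyl-6-(trimethylsilyl)phenyl trifluoromethanesulfonate | CCCC(O)c1c(OC)c(C)c(OCc2ccccc2)c(Cc2c(OCc3ccccc3)c(C)c(OS(=O)(=O)C(F)(F)F)c([Si](C)(C)C)c2OCc2ccccc2)c1OCc1ccccc1
F5 | step 9 | 3,5-bis(benzyloxy)-2-bromo-4-iodo-6-methylphenol | Cc1c(O)c(Br)c(OCc2ccccc2)c(I)c1OCc1ccccc1
F6 | step 9 | trimethylsilyl ether of F5 (not isolated) | Cc1c(O[Si](C)(C)C)c(Br)c(OCc2ccccc2)c(I)c1OCc1ccccc1
F7 | step 9 | 1-[4,6-bis(benzyloxy)-5-(chloromethyl)-2-methoxy-3-methylphenyl]butan-1-one | CCCC(=O)c1c(OCc2ccccc2)c(CCl)c(OCc2ccccc2)c(C)c1OC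
F8 | step 9 | [2,6-bis(benzyloxy)-3-butanoyl-4-methoxy-5-methylphenyl]methylzinc chloride | CCCC(=O)c1c(OCc2ccccc2)c(C[Zn]Cl)c(OCc2ccccc2)c(C)c1OC
F9 | step 4 | 1-[4,6-bis(benzyloxy)-5-bromo-2-methoxy-3-methylphenyl]butan-1-one | CCCC(=O)c1c(OCc2ccccc2)c(Br)c(OCc2ccccc2)c(C)c1OC
F10 | step 2 | 1,5-bis(benzyloxy)-2-bromo-3-methoxy-4-methylbenzene | COc1c(C)c(OCc2ccccc2)cc(OCc2ccccc2)c1Br
A1 | alternative 1 | benzannulation product: ring A tribenzyl ether with butyryl, ring B phenol with methoxy, methyl, triisopropylsilyl ether and no butyryl group | CCCC(=O)c1c(OCc2ccccc2)c(C)c(OCc2ccccc2)c(Cc2c(O)c(C)c(OC)cc2O[Si](C(C)C)(C(C)C)C(C)C)c1OCc1ccccc1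
A2 | alternative 1 | racemic 4-{[2,4,6-tris(benzyloxy)-3-butanoyl-5-methylphenyl]methyl}-3-(triisopropylsilyloxy)cyclobut-2-en-1-one | CCCC(=O)c1c(OCc2ccccc2)c(C)c(OCc2ccccc2)c(CC2C(=O)C=C2O[Si](C(C)C)(C(C)C)C(C)C)c1OCc1ccccc1
A3 | alternative 1 | 1-methoxypropyne | CC#COC
A4 | alternative 2 | methyl 3-{[2,6-bis(benzyloxy)-3-butanoyl-4-methoxy-5-methylphenyl]methyl}-2,4,6-trihydroxy-5-methylbenzoate | COC(=O)c1c(O)c(C)c(O)c(Cc2c(OCc3ccccc3)c(C)c(OC)c(C(=O)CCC)c2OCc2ccccc2)c1O
A5 | alternative 2 | methylmalonyl dichloride | CC(C(=O)Cl)C(=O)Cl
A6 | alternative 2 | 1-methoxy-1,3-bis(trimethylsilyloxy)-5-[2,6-bis(benzyloxy)-3-butanoyl-4-methoxy-5-methylphenyl]penta-1,3-diene (one geometrical isomer drawn; geometry is lost on aromatisation) | CO/C(O[Si](C)(C)C)=C\C(O[Si](C)(C)C)=C/Cc1c(OCc2ccccc2)c(C)c(OC)c(C(=O)CCC)c1OCc1ccccc1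
A7 | alternative 3 | target with ring B as its dibenzyl ether | CCCC(=O)c1c(O)c(C)c(O)c(Cc2c(OCc3ccccc3)c(C)c(OC)c(C(=O)CCC)c2OCc2ccccc2)c1O
A8 | alternative 3 | methyl 2-{[2,6-bis(benzyloxy)-3-butanoyl-4-methoxy-5-methylphenyl]methyl}-4-methyl-3,5,7-trioxodecanoate (mixture of diastereomers and tautomers; both stereocentres are lost on aromatisation) | COC(=O)C(Cc1c(OCc2ccccc2)c(C)c(OC)c(C(=O)CCC)c1OCc1ccccc1)C(=O)C(C)C(=O)CC(=O)CCC
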